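Locants used throughout are those of the furo[3,2-b]furan-2(3H)-one core: O1, C2 (carbonyl), C3, C3a, O4, C5, C6, C6a, with the side chain C1′–C12′ on C5.

## Analysis of the target

Plakortone N (22) is a cis-fused bicycle. A γ-lactone (O1, C2, C3, C3a, C6a) shares the C3a–C6a bond with a tetrahydrofuran (C3a, O4, C5, C6, C6a). C6a carries a methyl group, and C5 carries a methyl group and a 12-(4-hydroxyphenyl)dodecyl chain. The three stereocentres are 3aS, 5S and 6aS. C3a and C6a are tied by the ring fusion, which can only be cis, while C5 stands 1,3 to C6a across the C6 methylene. The C5 methyl lies on the face of O1 and C3, and the chain lies on the face of H-3a and the C6a methyl. C5 and C6a are fully substituted carbinol carbons. The two carbon substituents of C5 differ only as CH3 against CH2R, so no reaction next to C5 can be expected to distinguish its faces by steric bias. The absolute configuration of C5 therefore has to be brought in from outside, and the ring fusion has to be placed relative to it by another element of control. The sensitive points are the lactone, whose C3a–O4 bond is β to the carbonyl and can open by E1cB under strong base, the tertiary alkyl–oxygen bond at C6a under strong acid, and the free phenol. The strategy rests on one feature: the lactone is an acetate unit (C2, C3) bound by carbon to C3a and through O1 to C6a. These two atoms are the ends of an allyl unit C3a=C6a–C6 once C6 carries an oxygen, that is, a 3-acyloxy-2,3-dihydrofuran, in which a [3,3] shift followed by halolactonisation installs both bonds.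

## Retrosynthetic reasoning

**22 to 21.** The O–benzyl bond is cut last. The phenol must be masked through the organometallic and enolate steps, and a benzyl ether is removed by neutral hydrogenolysis, which touches neither the lactone nor the two tertiary C–O bonds.

**21 to 20.** The C6–H bond is traced back to a C6–I bond. The iodine is the trace left by the lactone-forming step. It sits trans to O1, so a two-electron reductant could expel the carboxylate and reopen the lactone. The forward step is therefore a radical chain reduction, which leaves a β-acyloxy radical intact.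

**20 to 16 (through 19, 18 and 17).** The O1–C6a and C3–C3a bonds are cut together. These are the two bonds that attach the acetate unit to the five-membered ether, and cutting them leaves the dihydrofuranyl acetate 16 with only two stereocentres. Forward, the silyl ketene acetal 17 must shift suprafacially to the silyl ester 18, so that the configuration of C6 is handed to C3a. The derived carboxylate 19 must then close onto C6a, which the short tether allows only in the cis sense. No other disconnection of the lactone sets C3a and C6a from a single, easily made carbinol centre.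

**16 to 15 to 14.** The acetate comes from the allylic alcohol 15, and 15 from the 3(2H)-furanone 14 by 1,2-reduction. The reduction has to be reagent-controlled, because the methyl and chain on C5 offer no useful facial bias, and the required alcohol is the one cis to the C5 methyl.

**14 to 12 (through 13).** The O4–C3a and C3a–C6a bonds are cut, which removes C3a as a one-carbon formyl equivalent. C3a is the only ring carbon without a substituent or a stereocentre. What remains is the α-hydroxy ethyl ketone 12, whose only enolisable position is the methylene that becomes C6a. Forward, aminomethylenation to 13 and acid-induced ring closure with loss of the amine give the furanone.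

**12 to 11 to 10.** The C6–C6a bond is cut as an ethyl Grignard addition to the N-methoxy-N-methylamide 11, which stops at the ketone. Amide 11 arises by aminolysis of the acyl acetal 10, which at the same time frees the tertiary hydroxyl and discards the auxiliary aldehyde.

**10 to 8 and 5 (through 9); 8 to 6 and 7.** The C5–C1′ bond is cut. The quaternary centre is built by self-regeneration of stereocentres: lactic acid 6 is condensed with aldehyde 7 to the cis acetal 8, whose acetal carbon stores the configuration while C5 is flattened in enolate 9. Alkylation by iodide 5 then occurs anti to the tert-butyl group. The (R) acid is needed, because the chain takes the place of the hydrogen with retention.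

**5 to 4 to 1 and 2 (through 3).** The aryl–C12′ bond is cut as a copper-catalysed coupling of Grignard reagent 3, made from bromide 1, with an excess of dibromide 2. Halide exchange then gives the iodide needed for the enolate alkylation.

## Alternatives that were turned down

**Alternative 1:** The C3=C3a bond of a butenolide and the C1′=C2′ bond of the chain are both cut by metathesis. Forward, the acrylate A2, (1S,4R)-1,4-dimethyl-4-(triethylsilyloxy)cyclopent-2-en-1-yl prop-2-enoate, and the chain alkene A3, 1-(benzyloxy)-4-(dodec-11-en-1-yl)benzene, are treated with second-generation Grubbs catalyst RuCl2(=CHPh)(H2IMes)(PCy3). The cyclopentene opens, the acrylate closes to the butenolide, and the liberated vinyl group cross-couples, giving A1, (5S)-5-{(2R,3E)-14-[4-(benzyloxy)phenyl]-2-methyl-2-(triethylsilyloxy)tetradec-3-en-1-yl}-5-methylfuran-2(5H)-one. Desilylation, oxa-Michael closure of O4 onto C3a and one hydrogenation would finish.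

- In its favour: both quaternary carbinol carbons come from one cis-disubstituted ring, so their relative configuration is fixed by a template and not relayed. The chain is attached late and convergently, and no halogen detour is needed. On these points it is stronger than the chosen route.
- Against it: A2 has to be made by desymmetrising a meso precursor with two tertiary hydroxyls, which acylating enzymes and catalysts handle poorly. A tertiary allylic acrylate is prone to ionisation. Both alkene carbons of the weakly strained cyclopentene adjoin quaternary centres, so ring opening should be slow against homodimerisation of A3. The cross metathesis then has to occur at a vinyl group on a fully substituted carbon.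
- Comparison: the chosen route is longer, but every bond is formed by a reaction class with close precedent, and the absolute configuration of C5 comes from lactic acid.

**Alternative 2:** The whole lactone is cut at once (C6a–C3a, C3–C2, C2–O1). Forward, the methyl ketone A5, (4S)-16-[4-(benzyloxy)phenyl]-4-(ethenyloxy)-4-methylhexadecan-2-one, reacts with carbon monoxide at (EBTHI)Ti(CO)2, a chiral divalent titanium complex, in a hetero-Pauson–Khand reaction. The product is A4, the benzyl ether of the target, which is the same compound as 21.

- In its favour: it has the best step economy of all four plans. Three bonds, two rings and both fusion stereocentres are made in one step, one deprotection from the target.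
- Against it: this carbonylative coupling is catalytic for aryl ketones, but dialkyl ketones form the oxatitanacycle reluctantly. The alkene is a vinyl ether, which places O4 β to titanium in the metallacycle (Ti–C3–C3a–O4), so β-alkoxide elimination would cleave the very ether bond of the ring. The configuration of C6a relative to the remote C5 would depend wholly on the ligand. A5 is a β-alkoxy ketone open to elimination, and vinylation of its hindered tertiary alcohol is difficult.
- Comparison: the chosen route needs more steps, but its stereochemical relay is enforced by ring geometry, not by catalyst discrimination on an untested substrate class.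

**Alternative 3:** The C5–C6 bond is cut. Forward, Rh2(OAc)4 decomposes the diazoketone A7, tert-butyl (3S)-3-({(2S)-14-[4-(benzyloxy)phenyl]tetradecan-2-yl}oxy)-5-diazo-4-oxopentanoate. The carbenoid inserts into the tertiary C5–H bond next to O4 with retention to give A6, tert-butyl 2-[(2S,5S)-5-{12-[4-(benzyloxy)phenyl]dodecyl}-5-methyl-3-oxotetrahydrofuran-2-yl]acetate. Methyl addition to the ketone anti to the C3a side chain and lactonisation would follow.

- In its favour: 1,5-insertion into an ether-activated tertiary C–H bond is the preferred mode. Retention turns an easily made secondary carbinol centre into quaternary C5, which answers the methyl-versus-chain problem at least as directly as the enolate alkylation used here.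
- Against it: A7 contains an ether between two secondary stereogenic carbons, and making it by substitution competes with elimination on the malate-type partner. In A6, C3a is α to the ketone and O4 is β to the ester, so epimerisation and retro-oxa-Michael opening threaten during methyl addition to an enolisable ketone.
- Comparison: step counts are similar. The chosen route avoids diazo chemistry and the difficult ether, and it sets C3a and C6a in one flask from a single carbinol centre.

Key step: step 10

Assumption: in the oxazaborolidine reduction of 14, the alkene arm with its in-plane C4 methyl is taken as the larger ketone substituent; the catalyst enantiomer that gives 15 is chosen by trial.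

## Route

Step 1
Reactants: 1 1-(benzyloxy)-4-bromobenzene; 2 1,12-dibromododecane
Product: 4 1-(benzyloxy)-4-(12-bromododecyl)benzene, via aryl Grignard reagent 3 (not isolated)
Conditions: Mg, THF, reflux; then 2 (3 equiv), Li2CuCl4 (3 mol%), THF, –10 → 23 °C
Reagents that add atoms: none
Why: Copper-catalysed coupling of an aryl Grignard reagent with a primary alkyl bromide; the excess of the symmetrical dibromide should keep double arylation low, and the benzyl aryl ether is inert to the Grignard reagent.

Step 2
Reactants: 4 1-(benzyloxy)-4-(12-bromododecyl)benzene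
Product: 5 1-(benzyloxy)-4-(12-iodododecyl)benzene
Conditions: NaI, acetone, reflux
Reagents that add atoms: sodium iodide, [Na+].[I-]
Why: Finkelstein exchange driven by precipitation of NaBr; the iodide is needed because the enolate of step 4 is too short-lived for a primary bromide.

Step 3
Reactants: 6 (R)-lactic acid; 7 pivalaldehyde
Product: 8 (2R,5R)-2-tert-butyl-5-methyl-1,3-dioxolan-4-one
Conditions: TsOH·H2O (cat.), H2SO4 (cat.), pentane, reflux, Dean–Stark; crystallisation from pentane at –78 °C
Reagents that add atoms: none
Why: Acid-catalysed acetalisation with azeotropic removal of water; the cis acetal is expected to predominate and to be purified by low-temperature crystallisation, and its new acetal centre (2R) stores the configuration of the lactate carbon.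

Step 4
Reactants: 8 (2R,5R)-2-tert-butyl-5-methyl-1,3-dioxolan-4-one; 5 1-(benzyloxy)-4-(12-iodododecyl)benzene
Product: 10 (2R,5S)-5-{12-[4-(benzyloxy)phenyl]dodecyl}-2-tert-butyl-5-methyl-1,3-dioxolan-4-one, via lithium enolate 9 (not isolated)
Conditions: LiN(iPr)2, THF, –78 °C; then 5, THF/DMPU, –78 → –30 °C
Reagents that add atoms: none
Why: Self-regeneration of stereocentres: deprotonation flattens C5 while the acetal centre persists, and the tert-butyl group shields one face of enolate 9, so the iodide enters trans to it, where the hydrogen was, and sets quaternary C5 as (S) with overall retention; alkylation of such dioxolanone enolates by primary iodides in a dipolar co-solvent is the known reaction type.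

Step 5
Reactants: 10 (2R,5S)-5-{12-[4-(benzyloxy)phenyl]dodecyl}-2-tert-butyl-5-methyl-1,3-dioxolan-4-one
Product: 11 (2S)-14-[4-(benzyloxy)phenyl]-2-hydroxy-N-methoxy-N,2-dimethyltetradecanamide
Conditions: MeNH(OMe)·HCl, iPrMgCl, THF, –20 → 0 °C
Reagents that add atoms: N,O-dimethylhydroxylamine hydrochloride, CNOC.Cl
Why: Aminolysis of the activated acyl acetal by the magnesium amide (Weinreb amide formation); ring opening expels the hemiacetal alkoxide, which loses pivalaldehyde and frees the tertiary hydroxyl without touching quaternary C5.

Step 6
Reactants: 11 (2S)-14-[4-(benzyloxy)phenyl]-2-hydroxy-N-methoxy-N,2-dimethyltetradecanamide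
Product: 12 (4S)-16-[4-(benzyloxy)phenyl]-4-hydroxy-4-methylhexadecan-3-one
Conditions: EtMgBr (3 equiv), THF, 0 → 23 °C; aq. NH4Cl
Reagents that add atoms: ethylmagnesium bromide, CC[Mg]Br
Why: Grignard addition to a Weinreb amide; the first equivalent deprotonates the hydroxyl and the chelated tetrahedral adduct survives until work-up, so the ketone is not exposed to the reagent and over-addition is not expected.

Step 7
Reactants: 12 (4S)-16-[4-(benzyloxy)phenyl]-4-hydroxy-4-methylhexadecan-3-one
Product: 14 (2S)-2-{12-[4-(benzyloxy)phenyl]dodecyl}-2,4-dimethylfuran-3(2H)-one, via enaminone 13 (not isolated)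
Conditions: tBuOCH(NMe2)2, toluene, 90 °C; then 1 M HCl, THF, 23 °C
Reagents that add atoms: tert-butoxybis(dimethylamino)methane, CN(C)C(OC(C)(C)C)N(C)C
Why: Aminomethylenation of the only enolisable position (the ethyl CH2) gives α′-hydroxy enaminone 13; under acid the tertiary hydroxyl adds to the iminium carbon and dimethylamine is lost, which is the known cyclisation of α′-hydroxy enaminones to 3(2H)-furanones; C5 is quaternary and cannot epimerise.

Step 8
Reactants: 14 (2S)-2-{12-[4-(benzyloxy)phenyl]dodecyl}-2,4-dimethylfuran-3(2H)-one
Product: 15 (2S,3R)-2-{12-[4-(benzyloxy)phenyl]dodecyl}-2,4-dimethyl-2,3-dihydrofuran-3-ol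
Conditions: Me-CBS oxazaborolidine (20 mol%) of the required handedness, catecholborane, toluene, –78 → –40 °C; aq. NaOH work-up, Et3N-deactivated silica
Reagents that add atoms: none
Why: Corey–Bakshi–Shibata 1,2-reduction of a cyclic α-substituted enone with catecholborane, which does not hydroborate the enol ether and cannot reduce this s-trans enone in the 1,4 sense; the appropriate catalyst enantiomer should bind the carbonyl lone pair away from the in-plane C4 methyl and deliver hydride to the face that carries the chain, giving the (3R) alcohol cis to the C2 methyl independently of the weak methyl/chain bias.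

Step 9
Reactants: 15 (2S,3R)-2-{12-[4-(benzyloxy)phenyl]dodecyl}-2,4-dimethyl-2,3-dihydrofuran-3-ol
Product: 16 (2S,3R)-2-{12-[4-(benzyloxy)phenyl]dodecyl}-2,4-dimethyl-2,3-dihydrofuran-3-yl acetate
Conditions: Ac2O, Et3N, DMAP (cat.), CH2Cl2, 0 °C
Reagents that add atoms: acetic anhydride, CC(=O)OC(C)=O
Why: DMAP-catalysed acylation of a hindered secondary alcohol under basic conditions, which keep the acid-labile allylic enol ether intact; the C–O bond of the carbinol is not touched, so the configuration is retained.

Step 10
Reactants: 16 (2S,3R)-2-{12-[4-(benzyloxy)phenyl]dodecyl}-2,4-dimethyl-2,3-dihydrofuran-3-yl acetate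
Product: 20 (3aS,5S,6R,6aR)-5-{12-[4-(benzyloxy)phenyl]dodecyl}-6-iodo-5,6a-dimethyltetrahydrofuro[3,2-b]furan-2(3H)-one, via silyl ketene acetal 17 (not isolated), via trimethylsilyl ester 18 (not isolated), via sodium carboxylate 19 (not isolated)
Conditions: Me3SiCl, Et3N, LiN(iPr)2, THF, –78 → 23 °C; then aq. NaHCO3, I2, 0 °C
Reagents that add atoms: iodine, II
Why: The lithium enolate of the acetate is trapped on oxygen as silyl ketene acetal 17, whose terminal carbon bonds to C3a while the C6–O bond breaks in a concerted [3,3] shift that moves the alkene to C6=C6a and gives silyl ester 18; this is the Ireland–Claisen rearrangement as known for esters of furanoid glycals, where the enol ether oxygen at the receiving terminus lets the shift run at or near room temperature. Because the allyl unit is held in the five-membered ring, the ketene acetal can reach C3a only on the face from which the C6 oxygen leaves, so (R)-C6 of 16 becomes (S)-C3a through either a boat-like or a chair-like arrangement, and since the new carbon is a CH2 the enolate geometry is of no consequence. Bicarbonate hydrolyses 18 to carboxylate 19, and iodine then brings about the iodolactonisation of this γ,δ-unsaturated acid, the closest precedent being the kinetic iodolactonisation of cycloalkenylacetic acids. The lactone closes by 5-exo-trig attack of the carboxylate oxygen on C6a anti to the iodonium ion, and the two-atom tether from C3a allows only the cis-fused bicycle, so C6a is controlled by C3a and the iodine on C6 ends up trans to O1. The step needs O-silylation in preference to C-silylation or self-condensation of the acetate enolate, which the low-temperature internal quench should provide, and it needs attack at C6a and not at C6, which is secured because C6a is the tertiary, cation-stabilising alkene carbon and the alternative would be a 6-endo closure to a bridged lactone at a carbon flanked by quaternary C5. The benzyl aryl ether is inert to the base, the silyl chloride and iodine under these conditions.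

Step 11
Reactants: 20 (3aS,5S,6R,6aR)-5-{12-[4-(benzyloxy)phenyl]dodecyl}-6-iodo-5,6a-dimethyltetrahydrofuro[3,2-b]furan-2(3H)-one
Product: 21 (3aS,5S,6aS)-5-{12-[4-(benzyloxy)phenyl]dodecyl}-5,6a-dimethyltetrahydrofuro[3,2-b]furan-2(3H)-one
Conditions: (Me3Si)3SiH, AIBN (cat.), toluene, 80 °C
Reagents that add atoms: none
Why: Radical chain dehalogenation; the secondary C6 radical abstracts hydrogen from the silane much faster than a β-acyloxy radical rearranges or fragments, so the lactone stays closed, and C6 becomes a methylene, which removes its stereocentre without touching C3a, C5 or C6a.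

Step 12
Reactants: 21 (3aS,5S,6aS)-5-{12-[4-(benzyloxy)phenyl]dodecyl}-5,6a-dimethyltetrahydrofuro[3,2-b]furan-2(3H)-one
Product: 22 plakortone N, (3aS,5S,6aS)-5-[12-(4-hydroxyphenyl)dodecyl]-5,6a-dimethyltetrahydrofuro[3,2-b]furan-2(3H)-one
Conditions: H2 (1 atm), 10% Pd/C, EtOAc/EtOH, 23 °C
Reagents that add atoms: none
Why: Hydrogenolysis of the benzyl aryl ether under neutral conditions; no halide is left to poison the catalyst, and the lactone and the two tertiary, non-benzylic C–O bonds are not cleaved.

## Compound list

1 | 1-(benzyloxy)-4-bromobenzene | Brc1ccc(OCc2ccccc2)cc1 | starting material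
2 | 1,12-dibromododecane | BrCCCCCCCCCCCCBr | starting material
3 | [4-(benzyloxy)phenyl]magnesium bromide | Br[Mg]c1ccc(OCc2ccccc2)cc1 | intermediate (not isolated)
4 | 1-(benzyloxy)-4-(12-bromododecyl)benzene | BrCCCCCCCCCCCCc1ccc(OCc2ccccc2)cc1 | intermediate
5 | 1-(benzyloxy)-4-(12-iodododecyl)benzene | ICCCCCCCCCCCCc1ccc(OCc2ccccc2)cc1 | intermediate
6 | (R)-lactic acid, (2R)-2-hydroxypropanoic acid | C[C@@H](O)C(=O)O | starting material
7 | pivalaldehyde, 2,2-dimethylpropanal | CC(C)(C)C=O | starting material
8 | (2R,5R)-2-tert-butyl-5-methyl-1,3-dioxolan-4-one | C[C@H]1O[C@@H](C(C)(C)C)OC1=O | intermediate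
9 | lithium (2R)-2-tert-butyl-5-methyl-1,3-dioxol-4-olate | CC1=C([O-])O[C@H](C(C)(C)C)O1.[Li+] | intermediate (not isolated)
10 | (2R,5S)-5-{12-[4-(benzyloxy)phenyl]dodecyl}-2-tert-butyl-5-methyl-1,3-dioxolan-4-one | C[C@@]1(CCCCCCCCCCCCc2ccc(OCc3ccccc3)cc2)O[C@@H](C(C)(C)C)OC1=O | intermediate
11 | (2S)-14-[4-(benzyloxy)phenyl]-2-hydroxy-N-methoxy-N,2-dimethyltetradecanamide | C[C@](O)(CCCCCCCCCCCCc1ccc(OCc2ccccc2)cc1)C(=O)N(C)OC | intermediate
12 | (4S)-16-[4-(benzyloxy)phenyl]-4-hydroxy-4-methylhexadecan-3-one | C[C@](O)(CCCCCCCCCCCCc1ccc(OCc2ccccc2)cc1)C(=O)CC | intermediate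
13 | (1E,4S)-16-[4-(benzyloxy)phenyl]-1-(dimethylamino)-4-hydroxy-2,4-dimethylhexadec-1-en-3-one | C[C@](O)(CCCCCCCCCCCCc1ccc(OCc2ccccc2)cc1)C(=O)/C(C)=C/N(C)C | intermediate (not isolated)
14 | (2S)-2-{12-[4-(benzyloxy)phenyl]dodecyl}-2,4-dimethylfuran-3(2H)-one | C[C@@]1(CCCCCCCCCCCCc2ccc(OCc3ccccc3)cc2)OC=C(C)C1=O | intermediate
15 | (2S,3R)-2-{12-[4-(benzyloxy)phenyl]dodecyl}-2,4-dimethyl-2,3-dihydrofuran-3-ol | O[C@@H]1C(C)=CO[C@@]1(C)CCCCCCCCCCCCc2ccc(OCc3ccccc3)cc2 | intermediate
16 | (2S,3R)-2-{12-[4-(benzyloxy)phenyl]dodecyl}-2,4-dimethyl-2,3-dihydrofuran-3-yl acetate | CC(=O)O[C@@H]1C(C)=CO[C@@]1(C)CCCCCCCCCCCCc2ccc(OCc3ccccc3)cc2 | intermediate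
17 | (2S,3R)-2-{12-[4-(benzyloxy)phenyl]dodecyl}-2,4-dimethyl-3-{[1-(trimethylsilyloxy)ethenyl]oxy}-2,3-dihydrofuran | C=C(O[Si](C)(C)C)O[C@@H]1C(C)=CO[C@@]1(C)CCCCCCCCCCCCc2ccc(OCc3ccccc3)cc2 | intermediate (not isolated)
18 | trimethylsilyl 2-[(2S,5S)-5-{12-[4-(benzyloxy)phenyl]dodecyl}-3,5-dimethyl-2,5-dihydrofuran-2-yl]acetate | C[C@]1(CCCCCCCCCCCCc2ccc(OCc3ccccc3)cc2)C=C(C)[C@H](CC(=O)O[Si](C)(C)C)O1 | intermediate (not isolated)
19 | sodium 2-[(2S,5S)-5-{12-[4-(benzyloxy)phenyl]dodecyl}-3,5-dimethyl-2,5-dihydrofuran-2-yl]acetate | C[C@]1(CCCCCCCCCCCCc2ccc(OCc3ccccc3)cc2)C=C(C)[C@H](CC(=O)[O-])O1.[Na+] | intermediate (not isolated)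
20 | (3aS,5S,6R,6aR)-5-{12-[4-(benzyloxy)phenyl]dodecyl}-6-iodo-5,6a-dimethyltetrahydrofuro[3,2-b]furan-2(3H)-one | C[C@]1(CCCCCCCCCCCCc2ccc(OCc3ccccc3)cc2)[C@@H](I)[C@]2(C)OC(=O)C[C@@H]2O1 | intermediate
21 | (3aS,5S,6aS)-5-{12-[4-(benzyloxy)phenyl]dodecyl}-5,6a-dimethyltetrahydrofuro[3,2-b]furan-2(3H)-one | C[C@]1(CCCCCCCCCCCCc2ccc(OCc3ccccc3)cc2)C[C@]2(C)OC(=O)C[C@@H]2O1 | intermediate
22 | plakortone N, (3aS,5S,6aS)-5-[12-(4-hydroxyphenyl)dodecyl]-5,6a-dimethyltetrahydrofuro[3,2-b]furan-2(3H)-one | C[C@]1(CCCCCCCCCCCCc2ccc(O)cc2)C[C@]2(C)OC(=O)C[C@@H]2O1 | target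

## Step count and least certain steps

Total: 12 steps. Longest linear sequence: 11 steps (steps 1, 2, 4, 5, 6, 7, 8, 9, 10, 11, 12); the branch through steps 3 and 4 is one step shorter.

**Step 10 (key step).** The most likely failures are C-silylation or self-condensation of the acetate enolate, and ionisation of the doubly activated allylic C6–O bond of 16 or 17 before the sigmatropic shift, which would lead to decomposition of the enol ether. The fallback avoids the enolate. It sets out from alcohol 15, which is heated with N,N-dimethylacetamide dimethyl acetal in toluene (Eschenmoser–Claisen rearrangement, neutral to slightly basic, same suprafacial transfer) to give 2-[(2S,5S)-5-{12-[4-(benzyloxy)phenyl]dodecyl}-3,5-dimethyl-2,5-dihydrofuran-2-yl]-N,N-dimethylacetamide F1. Treatment of this amide with I2 in aqueous THF, the known iodolactonisation of γ,δ-unsaturated N,N-dimethylamides through the iminium lactone, returns to the route at 20.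

**Step 8.** Three things may go wrong: poor facial selectivity because the two flanks of the ketone are of similar size, slow hydride transfer to the electron-rich vinylogous ester carbonyl, and acid-induced allylic transposition of the product during isolation. The fallback sets out from 14: Luche reduction (NaBH4, CeCl3·7H2O, MeOH, –78 °C) gives 15 together with its epimer (2S,3S)-2-{12-[4-(benzyloxy)phenyl]dodecyl}-2,4-dimethyl-2,3-dihydrofuran-3-ol F2. The two diastereomers are separated on base-deactivated silica, F2 is re-oxidised with MnO2 to 14 and recycled, and the route is rejoined at 15.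

**Step 4.** Alkylation of the thermally fragile enolate 9 by an unactivated and poorly soluble long-chain iodide may be slow, and the enolate may decompose before it is consumed. The fallback sets out from 9 (generated from 8) and uses a reactive electrophile:
- Allyl bromide gives (2R,5S)-5-allyl-2-tert-butyl-5-methyl-1,3-dioxolan-4-one F3.
- The chain partner 1-(benzyloxy)-4-(undec-10-en-1-yl)benzene F4 is made from Grignard reagent 3 and 11-bromoundec-1-ene with Li2CuCl4.
- Cross metathesis of F3 with F4 using second-generation Grubbs catalyst RuCl2(=CHPh)(H2IMes)(PCy3) gives (2R,5S)-5-{(2E)-12-[4-(benzyloxy)phenyl]dodec-2-en-1-yl}-2-tert-butyl-5-methyl-1,3-dioxolan-4-one F5.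
- Hydrogenation of the alkene with H2 and RhCl(PPh3)3, which leaves the benzyl ether in place, returns to the route at 10.

**Step 7.** Condensation at the hindered methylene of 12 may be incomplete, and prolonged heating under basic conditions could induce an α-ketol rearrangement that exchanges the substituents of the carbinol carbon. The fallback sets out from 12 and works through a silyl enol ether under Lewis-acid conditions:
- Me3SiOTf and Et3N give {[(4S)-16-[4-(benzyloxy)phenyl]-4-methylhexadec-2-ene-3,4-diyl]bis(oxy)}bis(trimethylsilane) F6.
- Mukaiyama-type reaction with HC(OMe)3 and BF3·OEt2 at –78 °C gives (4S)-16-[4-(benzyloxy)phenyl]-1,1-dimethoxy-2,4-dimethyl-4-(trimethylsilyloxy)hexadecan-3-one F7 as a mixture of C2 epimers.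
- Aqueous HCl in THF removes the silyl group and closes the ring with loss of methanol, returning to the route at 14.

## Further compounds

F1 | step 10 | 2-[(2S,5S)-5-{12-[4-(benzyloxy)phenyl]dodecyl}-3,5-dimethyl-2,5-dihydrofuran-2-yl]-N,N-dimethylacetamide | C[C@]1(CCCCCCCCCCCCc2ccc(OCc3ccccc3)cc2)C=C(C)[C@H](CC(=O)N(C)C)O1
F2 | step 8 | (2S,3S)-2-{12-[4-(benzyloxy)phenyl]dodecyl}-2,4-dimethyl-2,3-dihydrofuran-3-ol | O[C@H]1C(C)=CO[C@@]1(C)CCCCCCCCCCCCc2ccc(OCc3ccccc3)cc2
F3 | step 4 | (2R,5S)-5-allyl-2-tert-butyl-5-methyl-1,3-dioxolan-4-one | C[C@@]1(CC=C)O[C@@H](C(C)(C)C)OC1=O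
F4 | step 4 | 1-(benzyloxy)-4-(undec-10-en-1-yl)benzene | C=CCCCCCCCCCc1ccc(OCc2ccccc2)cc1
F5 | step 4 | (2R,5S)-5-{(2E)-12-[4-(benzyloxy)phenyl]dodec-2-en-1-yl}-2-tert-butyl-5-methyl-1,3-dioxolan-4-one | C[C@@]1(C/C=C/CCCCCCCCCc2ccc(OCc3ccccc3)cc2)O[C@@H](C(C)(C)C)OC1=O
F6 | step 7 | {[(4S)-16-[4-(benzyloxy)phenyl]-4-methylhexadec-2-ene-3,4-diyl]bis(oxy)}bis(trimethylsilane) | CC=C(O[Si](C)(C)C)[C@@](C)(O[Si](C)(C)C)CCCCCCCCCCCCc1ccc(OCc2ccccc2)cc1
F7 | step 7 | (4S)-16-[4-(benzyloxy)phenyl]-1,1-dimethoxy-2,4-dimethyl-4-(trimethylsilyloxy)hexadecan-3-one | COC(OC)C(C)C(=O)[C@@](C)(O[Si](C)(C)C)CCCCCCCCCCCCc1ccc(OCc2ccccc2)cc1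
A1 | alternative 1 | (5S)-5-{(2R,3E)-14-[4-(benzyloxy)phenyl]-2-methyl-2-(triethylsilyloxy)tetradec-3-en-1-yl}-5-methylfuran-2(5H)-one | O=C1C=C[C@](C)(C[C@@](C)(O[Si](CC)(CC)CC)/C=C/CCCCCCCCCCc2ccc(OCc3ccccc3)cc2)O1
A2 | alternative 1 | (1S,4R)-1,4-dimethyl-4-(triethylsilyloxy)cyclopent-2-en-1-yl prop-2-enoate | C=CC(=O)O[C@@]1(C)C[C@@](C)(O[Si](CC)(CC)CC)C=C1
A3 | alternative 1 | 1-(benzyloxy)-4-(dodec-11-en-1-yl)benzene | C=CCCCCCCCCCCc1ccc(OCc2ccccc2)cc1
A4 | alternative 2 | plakortone N benzyl ether, (3aS,5S,6aS)-5-{12-[4-(benzyloxy)phenyl]dodecyl}-5,6a-dimethyltetrahydrofuro[3,2-b]furan-2(3H)-one (identical with 21) | C[C@]1(CCCCCCCCCCCCc2ccc(OCc3ccccc3)cc2)C[C@]2(C)OC(=O)C[C@@H]2O1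
A5 | alternative 2 | (4S)-16-[4-(benzyloxy)phenyl]-4-(ethenyloxy)-4-methylhexadecan-2-one | CC(=O)C[C@@](C)(OC=C)CCCCCCCCCCCCc1ccc(OCc2ccccc2)cc1
A6 | alternative 3 | tert-butyl 2-[(2S,5S)-5-{12-[4-(benzyloxy)phenyl]dodecyl}-5-methyl-3-oxotetrahydrofuran-2-yl]acetate | C[C@]1(CCCCCCCCCCCCc2ccc(OCc3ccccc3)cc2)CC(=O)[C@H](CC(=O)OC(C)(C)C)O1
A7 | alternative 3 | tert-butyl (3S)-3-({(2S)-14-[4-(benzyloxy)phenyl]tetradecan-2-yl}oxy)-5-diazo-4-oxopentanoate | [N-]=[N+]=CC(=O)[C@H](CC(=O)OC(C)(C)C)O[C@@H](C)CCCCCCCCCCCCc1ccc(OCc2ccccc2)cc1
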